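Longipinane numbering. The route rests on disconnecting C5–C6, the bond joining the cyclobutane methine to the gem-dimethyl carbon within the seven-membered ring C4–C5–C6–C7–C8–C9–C10. The key step exploits the pseudo-diaxial 1,3-relationship across cyclobutane C4–C5–C11–C10, which holds the C10 side chain under C5. Hydrogen-atom transfer to an isopropenyl group gives the tertiary C6 radical, this adds to a C5 tosylhydrazone, and loss of sulfinate and N2 leaves C5–H. One operation closes the last ring, creates the quaternary carbon, sets C5 and erases the carbonyl. Its precursor is a verbenone-like bicyclo[3.1.1]heptenone bearing a cyclobutanone hydrazone and an open diester chain, assembled by vinylketene [2+2] cycloaddition.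

Key step: step 13

Numbering used in the text: C1 = ring ketone, C2=C3 (C3 bears CH3), C4 and C11 = cyclobutane bridgeheads (C11 next to C1), C5 = cyclobutane CH, C6 = C(CH3)2, C7 = CH–O-senecioyl, C8 = CH2, C9 = CH–O-tigloyl, C10 = quaternary C–CH3.
Assumption: steps 4 and 9 are reagent-controlled. Of each commercial chiral controller, the antipode that gives the drawn configuration is taken, so the isopinocampheyl groups are written without stereodescriptors.

Step 1
Reactants: 1 1-(tert-butyldimethylsilyloxy)propan-2-one; 2 diethyl [2-(methoxy(methyl)amino)-2-oxoethyl]phosphonate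
Product: 3 (E)-4-(tert-butyldimethylsilyloxy)-N-methoxy-N,3-dimethylbut-2-enamide
Conditions: NaH, THF, 0 °C to rt
Reagents that add atoms: none
Why: Horner–Wadsworth–Emmons olefination of an activated α-silyloxy ketone should place the amide carbonyl trans to the larger CH2OTBS group, so the E geometry that later defines C10 is fixed here (any Z isomer is removed by chromatography).

Step 2
Reactants: 3 (E)-4-(tert-butyldimethylsilyloxy)-N-methoxy-N,3-dimethylbut-2-enamide
Product: 4 (E)-4-(tert-butyldimethylsilyloxy)-3-methylbut-2-enal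
Conditions: DIBAL-H, THF, −78 °C; aq. Rochelle salt
Reagents that add atoms: none
Why: Hydride reduction of an N-methoxy-N-methylamide stops at the aldehyde oxidation level thanks to chelation by the N-methoxy group, and the alkene geometry is not touched.

Step 3
Reactants: 5 tert-butyl 3-methylbut-2-enoate
Product: 6 1-tert-butoxy-1-(tert-butyldimethylsilyloxy)-3-methylbuta-1,3-diene
Conditions: LDA, DMPU, THF, −78 °C; TBSCl
Reagents that add atoms: tert-butyldimethylsilyl chloride, CC(C)(C)[Si](C)(C)Cl
Why: Kinetic γ-deprotonation of the senecioate followed by O-silylation (silyl ketene acetal formation) gives the vinylogous nucleophile.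

Step 4
Reactants: 4 (E)-4-(tert-butyldimethylsilyloxy)-3-methylbut-2-enal; 6 1-tert-butoxy-1-(tert-butyldimethylsilyloxy)-3-methylbuta-1,3-diene
Product: 7 tert-butyl (2E,5S,6E)-8-(tert-butyldimethylsilyloxy)-5-hydroxy-3,7-dimethylocta-2,6-dienoate
Conditions: SiCl4, chiral binaphthyldiamine-derived bisphosphoramide (5 mol %), iPr2NEt (10 mol %), CH2Cl2, −78 °C; aq. KH2PO4
Reagents that add atoms: none
Why: In this catalytic enantioselective vinylogous Mukaiyama aldol reaction (Lewis-base-activated SiCl4), which is γ-selective because of the bulky ester and silyl groups, the phosphoramide-bound silicon cation shields one aldehyde face and should set the 5S carbinol (future C1), the only stereocentre that controls the bicyclic core.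

Step 5
Reactants: 7 tert-butyl (2E,5S,6E)-8-(tert-butyldimethylsilyloxy)-5-hydroxy-3,7-dimethylocta-2,6-dienoate
Product: 9 (2E,5S,6E)-5,8-bis(tert-butyldimethylsilyloxy)-3,7-dimethylocta-2,6-dienoic acid, via silyl ester 8 (not isolated)
Conditions: TBSOTf (excess), 2,6-lutidine, CH2Cl2, 0 °C to rt; then THF/H2O, cat. AcOH
Reagents that add atoms: tert-butyldimethylsilyl triflate, CC(C)(C)[Si](C)(C)OS(=O)(=O)C(F)(F)F
Why: The silyl triflate silylates the alcohol and also exchanges the tert-butyl ester for a labile silyl ester (loss of isobutene) that mild aqueous work-up hydrolyses, and the stereocentre is not involved.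

Step 6
Reactants: 9 (2E,5S,6E)-5,8-bis(tert-butyldimethylsilyloxy)-3,7-dimethylocta-2,6-dienoic acid
Product: 12 4-(tert-butyldimethylsilyloxy)-7-(tert-butyldimethylsilyloxymethyl)-7-methyl-2-methylidenebicyclo[3.1.1]heptan-6-one (CH3 syn and CH2OTBS anti to the C2–C4 bridge; 4-OTBS on the side of the carbonyl bridge), via acid chloride 10 (not isolated), via vinylketene 11 (not isolated)
Conditions: 1-chloro-N,N,2-trimethylprop-1-en-1-amine, CH2Cl2, 0 °C; then slow addition to Et3N, toluene, 110 °C, high dilution
Reagents that add atoms: none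
Why: In this intramolecular vinylketene–alkene [2+2] cycloaddition the ketene carbonyl carbon bonds to the less substituted alkene carbon to give the bridged bicyclo[3.1.1] skeleton, suprafacial addition to the E-alkene places CH3 syn and CH2OTBS anti to the three-carbon bridge, and the 5S silyloxy group takes the side of the new carbonyl bridge away from that CH3 (as in trans-verbenol), which selects the alkene face and so sets C4, C10 and C11.

Step 7
Reactants: 12 the bis-silyl cycloadduct
Product: 13 4-hydroxy-7-(hydroxymethyl)-7-methyl-2-methylidenebicyclo[3.1.1]heptan-6-one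
Conditions: HF·pyridine, pyridine, THF, 0 °C to rt
Reagents that add atoms: none
Why: Fluoride-mediated desilylation under mildly acidic conditions frees both alcohols and avoids the retro-aldol cleavage that a basic fluoride source could trigger in the β-hydroxy cyclobutanone.

Step 8
Reactants: 13 the keto diol
Product: 15 2,7-dimethyl-4,6-dioxobicyclo[3.1.1]hept-2-ene-7-carbaldehyde (CHO anti to the enone bridge), via methylidene diketo aldehyde 14 (not isolated)
Conditions: DMP, CH2Cl2, 0 °C to rt; then DBU (cat.), rt
Reagents that add atoms: none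
Why: Dess–Martin oxidation converts both alcohols at once and catalytic DBU moves the exocyclic alkene into conjugation (thermodynamic enone formation), which removes the spent carbinol stereocentre and delivers the verbenone-type enone.

Step 9
Reactants: 15 the enone keto aldehyde; 16 3-methylbut-3-en-2-one
Product: 18 7-[(1R)-1-hydroxy-4-methyl-3-oxopent-4-enyl]-2,7-dimethylbicyclo[3.1.1]hept-2-ene-4,6-dione (9R), via boron enolate 17 (not isolated)
Conditions: Ipc2BCl, Et3N, Et2O, 0 °C; then 15, −78 to −20 °C; MeOH, pH 7 buffer (no peroxide)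
Reagents that add atoms: none
Why: In this boron-mediated asymmetric aldol reaction of a methyl ketone the aldehyde is by far the most electrophilic carbonyl and has no useful facial bias of its own because its surroundings are almost mirror-symmetric, so the isopinocampheyl ligands should decide the 9R configuration.

Step 10
Reactants: 18 the 9R aldol; 19 (E)-2-methylbut-2-enal (tiglaldehyde)
Product: 20 (1R,3R)-1-(2,7-dimethyl-4,6-dioxobicyclo[3.1.1]hept-2-en-7-yl)-3-hydroxy-4-methylpent-4-enyl (E)-2-methylbut-2-enoate (9-tiglate with free 7R alcohol)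
Conditions: SmI2 (0.3 equiv), 19 (excess), THF, −10 °C
Reagents that add atoms: none
Why: In the Evans–Tishchenko reaction the aldehyde carbon, once bound to the C9 oxygen, delivers hydride intramolecularly to the samarium-activated ketone through a chair-like transition state, which should give the 1,3-anti (7R) alcohol and leave the tiglate on O9, so the two oxygens are differentiated.

Step 11
Reactants: 20 the hydroxy tiglate; 21 3-methylbut-2-enoyl chloride
Product: 22 the 7-senecioate 9-tiglate of the open-chain diketone (7R,9R)
Conditions: pyridine, DMAP (cat.), CH2Cl2, 0 °C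
Reagents that add atoms: none
Why: DMAP-catalysed acylation of the free allylic alcohol proceeds with retention at C7, and pyridine is used instead of a trialkylamine to avoid deconjugation of the senecioyl unit through its vinylketene.

Step 12
Reactants: 22 the diester diketone
Product: 23 the C5 (cyclobutanone) N-tosylhydrazone of 22
Conditions: TsNHNH2 (1 equiv), PPTS (cat.), EtOH/THF, rt
Reagents that add atoms: p-toluenesulfonyl hydrazide, Cc1ccc(cc1)S(=O)(=O)NN
Why: Acid-catalysed hydrazone condensation should favour the strained, unconjugated cyclobutanone over the hindered conjugated enone, and the absence of base protects the non-enolisable β-diketone from retro-Claisen cleavage.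

Step 13
Reactants: 23 the C5 tosylhydrazone
Product: 26 (4R,5S,7R,9R,10R,11R)-7-senecioyloxy-9-tigloyloxylongipin-2-en-1-one (target), via cyclised hydrazide 24 (not isolated), via diazene 25 (not isolated)
Conditions: Fe(acac)3 (0.3 equiv), PhSiH3, EtOH, high dilution, 60 °C; then NaOAc, 78 °C
Reagents that add atoms: none
Why: An iron hydride formed from Fe(acac)3, PhSiH3 and EtOH should transfer a hydrogen atom to the CH2 terminus of the isopropenyl group (Markovnikov MHAT), the nucleophilic tertiary C6 radical adds to the electrophilic C5 of the sulfonylhydrazone, the hydrazinyl radical is reduced and protonated to 24, and warming with acetate expels p-toluenesulfinate to give diazene 25, which loses N2 and leaves C5–H. The closest known reaction types are the HAT-initiated radical cyclisation of alkene-tethered ketone tosylhydrazones, radical cyclisation onto N-aziridinyl imines with loss of N2, and the sulfonylhydrazide-to-alkane collapse of the Caglioti reduction and of MHAT hydromethylation. The ring C4–C5–C6–C7–C8–C9–C10 closes in the 7-exo-trig mode onto C=N, helped by the pseudo-axial C10 chain, which lies under C5 and leaves only four rotatable bonds between the reacting centres. C5 is the only new stereocentre: the tethered radical can reach C5 only from the face anti to the enone bridge, nitrogen is pushed to the syn face, and the cage allows no inversion when N2 departs, so hydrogen takes the place of nitrogen. The step needs chemoselective HAT to the electron-neutral 1,1-disubstituted alkene in the presence of the enone, tiglate and senecioate, which as electron-poor trisubstituted alkenes are slow HAT acceptors and are either out of reach or too hindered to trap the radical, while high dilution suppresses intermolecular conjugate addition.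

Compound list
1 | 1-(tert-butyldimethylsilyloxy)propan-2-one | CC(=O)CO[Si](C)(C)C(C)(C)C | starting material
2 | diethyl [2-(methoxy(methyl)amino)-2-oxoethyl]phosphonate | CCOP(=O)(CC(=O)N(C)OC)OCC | starting material
3 | (E)-4-(tert-butyldimethylsilyloxy)-N-methoxy-N,3-dimethylbut-2-enamide | CON(C)C(=O)/C=C(\C)CO[Si](C)(C)C(C)(C)C | intermediate
4 | (E)-4-(tert-butyldimethylsilyloxy)-3-methylbut-2-enal | O=C/C=C(\C)CO[Si](C)(C)C(C)(C)C | intermediate
5 | tert-butyl 3-methylbut-2-enoate | CC(C)=CC(=O)OC(C)(C)C | starting material
6 | 1-tert-butoxy-1-(tert-butyldimethylsilyloxy)-3-methylbuta-1,3-diene | C=C(C)C=C(OC(C)(C)C)O[Si](C)(C)C(C)(C)C | intermediate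
7 | tert-butyl (2E,5S,6E)-8-(tert-butyldimethylsilyloxy)-5-hydroxy-3,7-dimethylocta-2,6-dienoate | CC(C)(C)OC(=O)/C=C(\C)C[C@H](O)/C=C(\C)CO[Si](C)(C)C(C)(C)C | intermediate
8 | tert-butyldimethylsilyl ester of 9 (not isolated) | CC(C)(C)[Si](C)(C)OC(=O)/C=C(\C)C[C@H](O[Si](C)(C)C(C)(C)C)/C=C(\C)CO[Si](C)(C)C(C)(C)C | intermediate
9 | (2E,5S,6E)-5,8-bis(tert-butyldimethylsilyloxy)-3,7-dimethylocta-2,6-dienoic acid | OC(=O)/C=C(\C)C[C@H](O[Si](C)(C)C(C)(C)C)/C=C(\C)CO[Si](C)(C)C(C)(C)C | intermediate
10 | acid chloride of 9 (not isolated) | ClC(=O)/C=C(\C)C[C@H](O[Si](C)(C)C(C)(C)C)/C=C(\C)CO[Si](C)(C)C(C)(C)C | intermediate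
11 | vinylketene from 10 (not isolated) | O=C=CC(=C)C[C@H](O[Si](C)(C)C(C)(C)C)/C=C(\C)CO[Si](C)(C)C(C)(C)C | intermediate
12 | 4-(TBSO)-7-(TBSOCH2)-7-methyl-2-methylidenebicyclo[3.1.1]heptan-6-one, C4/C10/C11 arranged as in 26 | CC(C)(C)[Si](C)(C)OC[C@@]1(C)[C@@H]2[C@@H](O[Si](C)(C)C(C)(C)C)CC(=C)[C@H]1C2=O | intermediate
13 | 4-hydroxy-7-(hydroxymethyl)-7-methyl-2-methylidenebicyclo[3.1.1]heptan-6-one | OC[C@@]1(C)[C@@H]2[C@@H](O)CC(=C)[C@H]1C2=O | intermediate
14 | 7-methyl-2-methylidene-4,6-dioxobicyclo[3.1.1]heptane-7-carbaldehyde (not isolated) | O=C[C@@]1(C)[C@@H]2C(=O)CC(=C)[C@H]1C2=O | intermediate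
15 | 2,7-dimethyl-4,6-dioxobicyclo[3.1.1]hept-2-ene-7-carbaldehyde | O=C[C@@]1(C)[C@@H]2C(=O)C=C(C)[C@H]1C2=O | intermediate
16 | 3-methylbut-3-en-2-one | CC(=O)C(C)=C | starting material
17 | diisopinocampheylboron enolate of 16 (not isolated) | C=C(C)C(=C)OB(C1CC2CC(C1C)C2(C)C)C1CC2CC(C1C)C2(C)C | intermediate
18 | 9R aldol, 7-[(1R)-1-hydroxy-4-methyl-3-oxopent-4-enyl]-2,7-dimethylbicyclo[3.1.1]hept-2-ene-4,6-dione | O[C@H](CC(=O)C(C)=C)[C@@]1(C)[C@@H]2C(=O)C=C(C)[C@H]1C2=O | intermediate
19 | (E)-2-methylbut-2-enal | C/C=C(\C)C=O | starting material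
20 | 9-tiglate with free 7R alcohol | C/C=C(\C)C(=O)O[C@H](C[C@@H](O)C(C)=C)[C@@]1(C)[C@@H]2C(=O)C=C(C)[C@H]1C2=O | intermediate
21 | 3-methylbut-2-enoyl chloride | CC(C)=CC(=O)Cl | starting material
22 | 7-senecioate 9-tiglate, open-chain diketone | C/C=C(\C)C(=O)O[C@H](C[C@@H](OC(=O)C=C(C)C)C(C)=C)[C@@]1(C)[C@@H]2C(=O)C=C(C)[C@H]1C2=O | intermediate
23 | C5 N-tosylhydrazone of 22 | C/C=C(\C)C(=O)O[C@H](C[C@@H](OC(=O)C=C(C)C)C(C)=C)[C@@]1(C)[C@@H]2C(=O)C=C(C)[C@H]1C2=NNS(=O)(=O)c1ccc(C)cc1 | intermediate
24 | cyclised C5 N'-tosylhydrazide (not isolated) | C/C=C(\C)C(=O)O[C@@H]1C[C@@H](OC(=O)C=C(C)C)C(C)(C)[C@]2(NNS(=O)(=O)c4ccc(C)cc4)[C@H]3C(=O)C=C(C)[C@@H]2[C@]31C | intermediate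
25 | C5 monoalkyl diazene (not isolated) | C/C=C(\C)C(=O)O[C@@H]1C[C@@H](OC(=O)C=C(C)C)C(C)(C)[C@]2(N=N)[C@H]3C(=O)C=C(C)[C@@H]2[C@]31C | intermediate
26 | (4R,5S,7R,9R,10R,11R)-7-senecioyloxy-9-tigloyloxylongipin-2-en-1-one | C/C=C(\C)C(=O)O[C@@H]1C[C@@H](OC(=O)C=C(C)C)C(C)(C)[C@@H]2[C@H]3C(=O)C=C(C)[C@@H]2[C@]31C | target

Total step count: 13. Longest linear sequence: 12 steps (steps 1, 2 and 4–13, from 1 to 26).

**Steps most likely to fail**

**Step 13.** The tertiary C6 radical may be quenched by a second hydrogen-atom transfer faster than it closes a seven-membered ring onto a fully substituted C=N carbon. The hydrazide may also collapse sluggishly. The fallback sets out from 22 and returns at 26. It dispenses with the hydrazone and removes the oxygen in separate, known operations.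
- Fe(acac)3/PhSiH3 in EtOH cyclises the same radical onto the free, strain-activated cyclobutanone carbonyl (known HAT-initiated alkene–ketone radical cyclisation) to give the C5 tertiary alcohol F1.
- Methyl chlorooxoacetate and DMAP convert it into the mixed methyl oxalate F2, which cannot eliminate because all β-hydrogens sit at bridgeheads.
- Bu3SnH/AIBN in refluxing toluene (Barton–McCombie-type deoxygenation of a tertiary oxalate) then gives 26, the cage again forcing hydrogen onto the face of the enone bridge.

**Step 6.** Dimerisation or oligomerisation of the vinylketene may outrun cycloaddition, because two allylic silyloxy groups lower the nucleophilicity of the alkene. Facial discrimination may also erode at 110 °C. The fallback sets out from 9 and returns at 12. It replaces the ketene by the more electrophilic keteniminium ion.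
- Acid chloride 10 and pyrrolidine give the pyrrolidine amide F3.
- Tf2O and 2,4,6-collidine in 1,2-dichloroethane (rt to 60 °C) generate the vinylketeniminium salt, which undergoes the same intramolecular [2+2] cycloaddition to the cyclobutaniminium triflate F4.
- Aqueous NaHCO3 hydrolyses F4 to 12.

**Step 10.** Hydride transfer from a conjugated aldehyde may be slow, so that retro-aldol cleavage or migration of the acyl group from O9 to O7 intervenes. The fallback sets out from 18 and returns at 22. It separates reduction from acylation.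
- Saksena–Evans reduction (Me4NBH(OAc)3, MeCN/AcOH, −30 °C) gives the 1,3-anti diol F5.
- The less hindered allylic C7 alcohol is acylated first with 21 and pyridine to give the 7-senecioate F6.
- The neopentyl C9 alcohol is then esterified with tiglic acid under Yamaguchi conditions to give 22.

Further compounds
F1 | step 13 | C5 tertiary alcohol (5-hydroxy derivative of 26) | C/C=C(\C)C(=O)O[C@@H]1C[C@@H](OC(=O)C=C(C)C)C(C)(C)[C@]2(O)[C@H]3C(=O)C=C(C)[C@@H]2[C@]31C
F2 | step 13 | C5 mixed methyl oxalate | C/C=C(\C)C(=O)O[C@@H]1C[C@@H](OC(=O)C=C(C)C)C(C)(C)[C@]2(OC(=O)C(=O)OC)[C@H]3C(=O)C=C(C)[C@@H]2[C@]31C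
F3 | step 6 | pyrrolidine amide of 9 | O=C(/C=C(\C)C[C@H](O[Si](C)(C)C(C)(C)C)/C=C(\C)CO[Si](C)(C)C(C)(C)C)N1CCCC1
F4 | step 6 | cyclobutaniminium triflate | CC(C)(C)[Si](C)(C)OC[C@@]1(C)[C@@H]2[C@@H](O[Si](C)(C)C(C)(C)C)CC(=C)[C@H]1C2=[N+]1CCCC1.[O-]S(=O)(=O)C(F)(F)F
F5 | step 10 | (7R,9R) 1,3-anti diol | O[C@H](C[C@@H](O)C(C)=C)[C@@]1(C)[C@@H]2C(=O)C=C(C)[C@H]1C2=O
F6 | step 10 | 7-senecioate with free C9 alcohol | O[C@H](C[C@@H](OC(=O)C=C(C)C)C(C)=C)[C@@]1(C)[C@@H]2C(=O)C=C(C)[C@H]1C2=O
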